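**Plan**

1. Numbering (carvone-type): C1 ketone carbon, C2 methyl-bearing epoxide carbon, C3, C4 (CH2), C5 (bears the side chain), C6 (bears the ring angelate); side chain C7(=CH2), C8 (angelate), C9, C10–C11 (epoxide).
2. Retrosynthesis cuts, in this order: the C1 ketone (back to the alcohol), the two epoxide oxygens (C10/C11, then C2/C3), the two angelate esters (ring, then side chain), the prenyl terminus (cross-metathesis) and C8–C9 (allylboration), C7–C8 (formyl from CO), and last the ring bonds C4–C5 and C1–C2.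
3. Enabling feature: the ring is a 6-oxygenated carvone. C1(=O)–C6(O)–C5 with exocyclic C7 is a 2-hydroxysuccinate (malate) pattern, with C5 enolisable next to carboxyl C7 and acyl carbon C1 next to carbinol C6. C2(Me)=C3–C4 is a (Z)-but-2-ene-1,3-diyl unit, nucleophilic at C2 and electrophilic at C4.
4. Forward: the cyclohexenone ring is closed first, in one flask, from a malate-derived amide ester and (Z)-1-bromo-3-iodobut-2-ene ([3+3]). The side chain is then grown from the C7 carboxyl (methyl ketone, enol triflate, enal, allyl, prenyl). Each angelate is installed in its own step, before and after removal of the triethylsilyl group, and the three oxidations come last.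
5. Stereochemistry: C6 from L-malic acid; C5 by chelate-controlled anti alkylation; the temporary C1 alcohol (Luche) directs the C2/C3 epoxide; C8 by reagent-controlled allylboration; C10 by the D-fructose-derived dioxirane.

Key step: step 5

Assumption: the acetonide of L-malic acid, but-2-yn-1-ol, angelic acid and a preformed, salt-free solution of (−)-B-allyldiisopinocampheylborane are taken as available; acids set free in silylations and acylations are bound by the amine base present.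

**Route**

Step 1
Reactants: 1 but-2-yn-1-ol
Product: 2 (2Z)-3-iodobut-2-en-1-ol
Conditions: NaAlH2(OCH2CH2OMe)2, THF, 0 °C to rt; then I2, −78 °C to rt
Reagents that add atoms: iodine, II
Why: Alkoxide-directed trans-hydroalumination puts aluminium on C3 cis to the CH2O group, and iodinolysis with retention gives the Z iodide (hydroalumination–iodination of a propargylic alcohol).

Step 2
Reactants: 2 (2Z)-3-iodobut-2-en-1-ol
Product: 3 (2Z)-1-bromo-3-iodobut-2-ene
Conditions: CBr4, PPh3, CH2Cl2, 0 °C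
Reagents that add atoms: carbon tetrabromide, BrC(Br)(Br)Br
Why: Appel bromination replaces the primary allylic hydroxyl by SN2 without touching the alkenyl iodide or its geometry.

Step 3
Reactants: 4 [(4S)-2,2-dimethyl-5-oxo-1,3-dioxolan-4-yl]acetic acid
Product: 5 tert-butyl [(4S)-2,2-dimethyl-5-oxo-1,3-dioxolan-4-yl]acetate
Conditions: tert-butyl 2,2,2-trichloroacetimidate (2 equiv), CH2Cl2/cyclohexane, rt
Reagents that add atoms: tert-butyl 2,2,2-trichloroacetimidate, CC(C)(C)OC(=N)C(Cl)(Cl)Cl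
Why: The free acid protonates the imidate and is tert-butylated under neutral conditions that leave the dioxolanone intact (trichloroacetimidate esterification), which differentiates the two malate carboxyls.

Step 4
Reactants: 5 tert-butyl [(4S)-2,2-dimethyl-5-oxo-1,3-dioxolan-4-yl]acetate
Product: 6 tert-butyl (3S)-3-hydroxy-4-(morpholin-4-yl)-4-oxobutanoate
Conditions: morpholine (1.2 equiv), THF, 0 °C to rt
Reagents that add atoms: morpholine, C1COCCN1
Why: Aminolysis of the activated dioxolanone acyl group releases acetone and gives the α-hydroxy morpholine amide while the hindered tert-butyl ester is untouched.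

Step 5
Reactants: 6 tert-butyl (3S)-3-hydroxy-4-(morpholin-4-yl)-4-oxobutanoate; 3 (2Z)-1-bromo-3-iodobut-2-ene
Product: 9 tert-butyl (1R,2S)-2-hydroxy-4-methyl-3-oxocyclohex-4-ene-1-carboxylate, via alkylated hydroxy amide 7 (not isolated), via cyclic lithium hemiaminal 8 (not isolated)
Conditions: LiN(SiMe3)2 (2.2 equiv), THF, −78 to −20 °C; 3 (1.2 equiv), −78 to −15 °C; then t-BuLi (4.6 equiv), −78 °C; aq. NH4Cl
Reagents that add atoms: none
Why: LiN(SiMe3)2 converts 6 into the chelated alkoxide–ester-enolate dianion, which is C-alkylated by the allylic bromide of 3 on the face anti to the C6 substituent (Fráter–Seebach alkylation), forming C4–C5 and setting C5 (2R,3S in 7) under control of the malate-derived C6 centre. Iodine–lithium exchange on the (Z)-alkenyl iodide of 7 then gives, with retention, an alkenyllithium that adds to the morpholine amide carbonyl (Parham-type cyclo-acylation), forming C1–C2; the chelated hemiaminal 8 survives until work-up and only then collapses to enone 9, so no second addition occurs. The closest known reaction type is the two-stage annulation of enolates with bifunctional (Z)-3-halo-allyl halides followed by intramolecular carbonyl addition, here run in one flask. The six-membered ring closes in the 6-exo-trig mode, the Z geometry of 3 holding the carbanion cis to the tether. The selectivities needed are C- over O-alkylation and SN2 over SN2' (chelated enolate, hindered iodine-bearing terminus), amide over ester acylation (the tert-butyl ester is too hindered for 5-exo attack or for t-BuLi at −78 °C, while the amide is activated by the neighbouring lithium alkoxide), and no re-enolisation at C5 (the regenerated silazide is too weak a base at −78 °C).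

Step 6
Reactants: 9 tert-butyl (1R,2S)-2-hydroxy-4-methyl-3-oxocyclohex-4-ene-1-carboxylate
Product: 10 tert-butyl (1R,2S)-4-methyl-3-oxo-2-[(triethylsilyl)oxy]cyclohex-4-ene-1-carboxylate
Conditions: Et3SiCl, imidazole, CH2Cl2, 0 °C
Reagents that add atoms: chlorotriethylsilane, CC[Si](Cl)(CC)CC
Why: Silylation under mild base masks O6 as the acid-labile triethylsilyl ether without enolising the α-hydroxy enone (silyl ether formation).

Step 7
Reactants: 10 tert-butyl (1R,2S)-4-methyl-3-oxo-2-[(triethylsilyl)oxy]cyclohex-4-ene-1-carboxylate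
Product: 11 tert-butyl (1R,2S,3S)-3-hydroxy-4-methyl-2-[(triethylsilyl)oxy]cyclohex-4-ene-1-carboxylate
Conditions: NaBH4, CeCl3·7H2O, MeOH, −78 °C
Reagents that add atoms: none
Why: In the Luche 1,2-reduction hydride adds axially to C1 of the half-chair with the C5 ester and C6 silyloxy groups equatorial, giving the equatorial C1 alcohol cis to the C5 substituent and trans to O6 (as in carvone to cis-carveol).

Step 8
Reactants: 11 tert-butyl (1R,2S,3S)-3-hydroxy-4-methyl-2-[(triethylsilyl)oxy]cyclohex-4-ene-1-carboxylate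
Product: 13 (1R,2S,3S)-3-[(tert-butyldimethylsilyl)oxy]-4-methyl-2-[(triethylsilyl)oxy]cyclohex-4-ene-1-carboxylic acid, via silyl ester 12 (not isolated)
Conditions: TBSOTf (3.5 equiv), 2,6-lutidine, CH2Cl2, 0 °C to rt; then K2CO3, MeOH/H2O, 0 °C
Reagents that add atoms: tert-butyldimethylsilyl trifluoromethanesulfonate, CC(C)(C)[Si](C)(C)OS(=O)(=O)C(F)(F)F
Why: The silyl triflate silylates the allylic alcohol and, by O-silylation of the ester carbonyl with loss of isobutene, turns the tert-butyl ester into silyl ester 12, which mild basic methanolysis cleaves to the acid while both silyl ethers stay (silyl triflate-mediated tert-butyl ester cleavage).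

Step 9
Reactants: 13 (1R,2S,3S)-3-[(tert-butyldimethylsilyl)oxy]-4-methyl-2-[(triethylsilyl)oxy]cyclohex-4-ene-1-carboxylic acid
Product: 14 1-[(1R,2S,3S)-3-[(tert-butyldimethylsilyl)oxy]-4-methyl-2-[(triethylsilyl)oxy]cyclohex-4-en-1-yl]ethan-1-one
Conditions: MeLi (3 equiv), Et2O, 0 °C; inverse quench into aq. NH4Cl
Reagents that add atoms: methyllithium, [Li]C
Why: MeLi adds to the lithium carboxylate to give a stable gem-diolate that releases the methyl ketone only on quench (carboxylic acid to methyl ketone), with C5 remaining in its thermodynamically preferred equatorial configuration.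

Step 10
Reactants: 14 1-[(1R,2S,3S)-3-[(tert-butyldimethylsilyl)oxy]-4-methyl-2-[(triethylsilyl)oxy]cyclohex-4-en-1-yl]ethan-1-one
Product: 15 1-[(1R,2S,3S)-3-[(tert-butyldimethylsilyl)oxy]-4-methyl-2-[(triethylsilyl)oxy]cyclohex-4-en-1-yl]ethenyl trifluoromethanesulfonate
Conditions: KN(SiMe3)2, THF, −78 °C; then PhNTf2, −78 to 0 °C
Reagents that add atoms: N-phenylbis(trifluoromethanesulfonimide), O=S(=O)(N(c1ccccc1)S(=O)(=O)C(F)(F)F)C(F)(F)F
Why: Kinetic deprotonation at the unhindered methyl group and O-triflation of the potassium enolate give the terminal enol triflate, the C5 methine proton being shielded by its two substituted neighbours (enol triflate formation).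

Step 11
Reactants: 15 1-[(1R,2S,3S)-3-[(tert-butyldimethylsilyl)oxy]-4-methyl-2-[(triethylsilyl)oxy]cyclohex-4-en-1-yl]ethenyl trifluoromethanesulfonate
Product: 16 2-[(1S,2S,3S)-3-[(tert-butyldimethylsilyl)oxy]-4-methyl-2-[(triethylsilyl)oxy]cyclohex-4-en-1-yl]prop-2-enal
Conditions: Pd(PPh3)4 (5 mol%), CO (1 atm), Bu3SnH (slow addition), THF, 50 °C
Reagents that add atoms: carbon monoxide, [C-]#[O+]
Why: Oxidative addition of the enol triflate to the palladium catalyst, CO insertion and hydride transfer from tin give the 2-substituted acrolein (palladium-catalysed formylation of enol triflates).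

Step 12
Reactants: 16 2-[(1S,2S,3S)-3-[(tert-butyldimethylsilyl)oxy]-4-methyl-2-[(triethylsilyl)oxy]cyclohex-4-en-1-yl]prop-2-enal
Product: 17 (3S)-2-[(1S,2S,3S)-3-[(tert-butyldimethylsilyl)oxy]-4-methyl-2-[(triethylsilyl)oxy]cyclohex-4-en-1-yl]hexa-1,5-dien-3-ol
Conditions: (−)-Ipc2B(allyl), Et2O, −78 °C; then NaOH, H2O2, 0 °C to rt
Reagents that add atoms: (−)-B-allyldiisopinocampheylborane [from (+)-α-pinene], C=CCB([C@@H]1C[C@@H]2C[C@H]([C@H]1C)C2(C)C)[C@@H]1C[C@@H]2C[C@H]([C@H]1C)C2(C)C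
Why: In the reagent-controlled Brown allylboration the borane from (+)-α-pinene transfers allyl through a chair transition state to the Si face of the aldehyde, which for an alkenyl aldehyde (as for benzaldehyde) gives the 8S carbinol.

Step 13
Reactants: 17 (3S)-2-[(1S,2S,3S)-3-[(tert-butyldimethylsilyl)oxy]-4-methyl-2-[(triethylsilyl)oxy]cyclohex-4-en-1-yl]hexa-1,5-dien-3-ol
Product: 18 (3S)-2-[(1S,2S,3S)-3-[(tert-butyldimethylsilyl)oxy]-4-methyl-2-[(triethylsilyl)oxy]cyclohex-4-en-1-yl]-6-methylhepta-1,5-dien-3-ol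
Conditions: 2-methylbut-2-ene (excess), second-generation Grubbs catalyst (RuCl2(=CHPh)(PCy3)(H2IMes), 5 mol%), CH2Cl2, 40 °C
Reagents that add atoms: 2-methylbut-2-ene, CC=C(C)C
Why: Cross-metathesis of the monosubstituted alkene with excess 2-methylbut-2-ene installs the prenyl terminus, while the 1,1-disubstituted and the ring trisubstituted alkenes are too hindered to enter the carbene cycle (olefin cross-metathesis).

Step 14
Reactants: 18 (3S)-2-[(1S,2S,3S)-3-[(tert-butyldimethylsilyl)oxy]-4-methyl-2-[(triethylsilyl)oxy]cyclohex-4-en-1-yl]-6-methylhepta-1,5-dien-3-ol; 19 angelic acid, (2Z)-2-methylbut-2-enoic acid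
Product: 20 (3S)-2-[(1S,2S,3S)-3-[(tert-butyldimethylsilyl)oxy]-4-methyl-2-[(triethylsilyl)oxy]cyclohex-4-en-1-yl]-6-methylhepta-1,5-dien-3-yl (2Z)-2-methylbut-2-enoate
Conditions: 19 (1.5 equiv), 2,4,6-trichlorobenzoyl chloride, Et3N, toluene, rt; then 18, 80 °C
Reagents that add atoms: none
Why: The preformed mixed anhydride of angelic acid acylates the only free hydroxyl (C8–OH, both ring oxygens being silylated) without a nucleophilic catalyst, which is the established way to form an angelate without Z to E isomerisation (Yamaguchi-type esterification).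

Step 15
Reactants: 20 (3S)-2-[(1S,2S,3S)-3-[(tert-butyldimethylsilyl)oxy]-4-methyl-2-[(triethylsilyl)oxy]cyclohex-4-en-1-yl]-6-methylhepta-1,5-dien-3-yl (2Z)-2-methylbut-2-enoate
Product: 21 (3S)-2-[(1S,2S,3S)-3-[(tert-butyldimethylsilyl)oxy]-2-hydroxy-4-methylcyclohex-4-en-1-yl]-6-methylhepta-1,5-dien-3-yl (2Z)-2-methylbut-2-enoate
Conditions: PPTS, MeOH/CH2Cl2, 0 °C
Reagents that add atoms: none
Why: Mild acidic methanolysis removes the triethylsilyl ether far faster than the secondary tert-butyldimethylsilyl ether and leaves the angelate alone, freeing O6 while O1 stays masked (selective silyl ether cleavage).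

Step 16
Reactants: 21 (3S)-2-[(1S,2S,3S)-3-[(tert-butyldimethylsilyl)oxy]-2-hydroxy-4-methylcyclohex-4-en-1-yl]-6-methylhepta-1,5-dien-3-yl (2Z)-2-methylbut-2-enoate; 19 angelic acid, (2Z)-2-methylbut-2-enoic acid
Product: 22 (1S,2S,6S)-2-[(tert-butyldimethylsilyl)oxy]-3-methyl-6-[(3S)-6-methyl-3-{[(2Z)-2-methylbut-2-enoyl]oxy}hepta-1,5-dien-2-yl]cyclohex-3-en-1-yl (2Z)-2-methylbut-2-enoate
Conditions: 19 (3 equiv), 2,4,6-trichlorobenzoyl chloride, Et3N, toluene, rt; then 21, 80 °C
Reagents that add atoms: none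
Why: A second molecule of angelic acid, again as its preformed mixed anhydride and without a nucleophilic catalyst, acylates the ring C6 hydroxyl with retention of the Z geometry, the existing C8 ester being inert under these conditions (Yamaguchi-type esterification).

Step 17
Reactants: 22 (1S,2S,6S)-2-[(tert-butyldimethylsilyl)oxy]-3-methyl-6-[(3S)-6-methyl-3-{[(2Z)-2-methylbut-2-enoyl]oxy}hepta-1,5-dien-2-yl]cyclohex-3-en-1-yl (2Z)-2-methylbut-2-enoate
Product: 23 (1S,2S,6S)-2-hydroxy-3-methyl-6-[(3S)-6-methyl-3-{[(2Z)-2-methylbut-2-enoyl]oxy}hepta-1,5-dien-2-yl]cyclohex-3-en-1-yl (2Z)-2-methylbut-2-enoate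
Conditions: HF·pyridine, pyridine, THF, 0 °C to rt
Reagents that add atoms: none
Why: Buffered HF·pyridine cleaves the tert-butyldimethylsilyl ether without hydrolysing or isomerising the angelates (fluoride desilylation).

Step 18
Reactants: 23 (1S,2S,6S)-2-hydroxy-3-methyl-6-[(3S)-6-methyl-3-{[(2Z)-2-methylbut-2-enoyl]oxy}hepta-1,5-dien-2-yl]cyclohex-3-en-1-yl (2Z)-2-methylbut-2-enoate
Product: 24 (1R,2R,3S,4S,6S)-2-hydroxy-1-methyl-4-[(3S)-6-methyl-3-{[(2Z)-2-methylbut-2-enoyl]oxy}hepta-1,5-dien-2-yl]-7-oxabicyclo[4.1.0]heptan-3-yl (2Z)-2-methylbut-2-enoate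
Conditions: VO(acac)2 (5 mol%), t-BuOOH, CH2Cl2, 0 °C to rt
Reagents that add atoms: tert-butyl hydroperoxide, CC(C)(C)OO
Why: The vanadium alkoxide–peroxide complex delivers oxygen to the face of the C2=C3 alkene syn to the C1 hydroxyl, setting C2 and C3 cis to the C5 side chain, while the prenyl, methylene and angelate alkenes lack a free allylic hydroxyl and stay (hydroxyl-directed epoxidation).

Step 19
Reactants: 24 (1R,2R,3S,4S,6S)-2-hydroxy-1-methyl-4-[(3S)-6-methyl-3-{[(2Z)-2-methylbut-2-enoyl]oxy}hepta-1,5-dien-2-yl]-7-oxabicyclo[4.1.0]heptan-3-yl (2Z)-2-methylbut-2-enoate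
Product: 25 (1R,2R,3S,4S,6S)-4-[(3S)-4-[(2R)-3,3-dimethyloxiran-2-yl]-3-{[(2Z)-2-methylbut-2-enoyl]oxy}but-1-en-2-yl]-2-hydroxy-1-methyl-7-oxabicyclo[4.1.0]heptan-3-yl (2Z)-2-methylbut-2-enoate
Conditions: D-fructose-derived ketone (1,2:4,5-di-O-isopropylidene-β-D-erythro-2,3-hexodiulo-2,6-pyranose, 1 equiv), KHSO5 (as 2KHSO5·KHSO4·K2SO4), NaHCO3, aq. Na2EDTA, MeCN, 0 °C
Reagents that add atoms: potassium peroxymonosulfate, [K+].[O-]S(=O)(=O)OO
Why: In the Shi epoxidation the dioxirane from the D-fructose-derived ketone attacks the electron-rich trisubstituted prenyl alkene through the spiro transition state that gives the 10R epoxide, while the 1,1-disubstituted alkene and the electron-poor angelates react far more slowly.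

Step 20
Reactants: 25 (1R,2R,3S,4S,6S)-4-[(3S)-4-[(2R)-3,3-dimethyloxiran-2-yl]-3-{[(2Z)-2-methylbut-2-enoyl]oxy}but-1-en-2-yl]-2-hydroxy-1-methyl-7-oxabicyclo[4.1.0]heptan-3-yl (2Z)-2-methylbut-2-enoate
Product: 26 (1S,3S,4S,6S)-4-[(3S)-4-[(2R)-3,3-dimethyloxiran-2-yl]-3-{[(2Z)-2-methylbut-2-enoyl]oxy}but-1-en-2-yl]-1-methyl-2-oxo-7-oxabicyclo[4.1.0]heptan-3-yl (2Z)-2-methylbut-2-enoate (target)
Conditions: Dess–Martin periodinane, NaHCO3, CH2Cl2, 0 °C to rt
Reagents that add atoms: none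
Why: Dess–Martin oxidation of the secondary alcohol under buffered neutral conditions gives the α,β-epoxy ketone without epimerising C6 or opening either epoxide.

**Compound list**

1 | but-2-yn-1-ol | CC#CCO | starting material
2 | (2Z)-3-iodobut-2-en-1-ol | C/C(I)=C/CO | intermediate
3 | (2Z)-1-bromo-3-iodobut-2-ene | C/C(I)=C/CBr | intermediate
4 | [(4S)-2,2-dimethyl-5-oxo-1,3-dioxolan-4-yl]acetic acid | O=C1OC(C)(C)O[C@H]1CC(=O)O | starting material
5 | tert-butyl [(4S)-2,2-dimethyl-5-oxo-1,3-dioxolan-4-yl]acetate | O=C1OC(C)(C)O[C@H]1CC(=O)OC(C)(C)C | intermediate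
6 | tert-butyl (3S)-3-hydroxy-4-(morpholin-4-yl)-4-oxobutanoate | O=C(N1CCOCC1)[C@H](CC(=O)OC(C)(C)C)O | intermediate
7 | tert-butyl (2R,3S)-3-hydroxy-2-[(2Z)-3-iodobut-2-en-1-yl]-4-(morpholin-4-yl)-4-oxobutanoate (present as lithium alkoxide) | CC(C)(C)OC(=O)[C@@H]([C@H](O)C(=O)N1CCOCC1)C/C=C(/C)I | intermediate
8 | tert-butyl (1R,2S)-2,3-dihydroxy-4-methyl-3-(morpholin-4-yl)cyclohex-4-ene-1-carboxylate (present as dilithium alkoxide, C3 not defined) | CC(C)(C)OC(=O)[C@@H]1CC=C(C)C(O)(N2CCOCC2)[C@H]1O | intermediate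
9 | tert-butyl (1R,2S)-2-hydroxy-4-methyl-3-oxocyclohex-4-ene-1-carboxylate | CC(C)(C)OC(=O)[C@@H]1CC=C(C)C(=O)[C@H]1O | intermediate
10 | tert-butyl (1R,2S)-4-methyl-3-oxo-2-[(triethylsilyl)oxy]cyclohex-4-ene-1-carboxylate | CC(C)(C)OC(=O)[C@@H]1CC=C(C)C(=O)[C@H]1O[Si](CC)(CC)CC | intermediate
11 | tert-butyl (1R,2S,3S)-3-hydroxy-4-methyl-2-[(triethylsilyl)oxy]cyclohex-4-ene-1-carboxylate | CC(C)(C)OC(=O)[C@@H]1CC=C(C)[C@H](O)[C@H]1O[Si](CC)(CC)CC | intermediate
12 | tert-butyldimethylsilyl (1R,2S,3S)-3-[(tert-butyldimethylsilyl)oxy]-4-methyl-2-[(triethylsilyl)oxy]cyclohex-4-ene-1-carboxylate | CC(C)(C)[Si](C)(C)OC(=O)[C@@H]1CC=C(C)[C@H](O[Si](C)(C)C(C)(C)C)[C@H]1O[Si](CC)(CC)CC | intermediate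
13 | (1R,2S,3S)-3-[(tert-butyldimethylsilyl)oxy]-4-methyl-2-[(triethylsilyl)oxy]cyclohex-4-ene-1-carboxylic acid | OC(=O)[C@@H]1CC=C(C)[C@H](O[Si](C)(C)C(C)(C)C)[C@H]1O[Si](CC)(CC)CC | intermediate
14 | 1-[(1R,2S,3S)-3-[(tert-butyldimethylsilyl)oxy]-4-methyl-2-[(triethylsilyl)oxy]cyclohex-4-en-1-yl]ethan-1-one | CC(=O)[C@@H]1CC=C(C)[C@H](O[Si](C)(C)C(C)(C)C)[C@H]1O[Si](CC)(CC)CC | intermediate
15 | 1-[(1R,2S,3S)-3-[(tert-butyldimethylsilyl)oxy]-4-methyl-2-[(triethylsilyl)oxy]cyclohex-4-en-1-yl]ethenyl trifluoromethanesulfonate | C=C(OS(=O)(=O)C(F)(F)F)[C@@H]1CC=C(C)[C@H](O[Si](C)(C)C(C)(C)C)[C@H]1O[Si](CC)(CC)CC | intermediate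
16 | 2-[(1S,2S,3S)-3-[(tert-butyldimethylsilyl)oxy]-4-methyl-2-[(triethylsilyl)oxy]cyclohex-4-en-1-yl]prop-2-enal | O=CC(=C)[C@@H]1CC=C(C)[C@H](O[Si](C)(C)C(C)(C)C)[C@H]1O[Si](CC)(CC)CC | intermediate
17 | (3S)-2-[(1S,2S,3S)-3-[(tert-butyldimethylsilyl)oxy]-4-methyl-2-[(triethylsilyl)oxy]cyclohex-4-en-1-yl]hexa-1,5-dien-3-ol | C=C([C@H](CC=C)O)[C@@H]1CC=C(C)[C@H](O[Si](C)(C)C(C)(C)C)[C@H]1O[Si](CC)(CC)CC | intermediate
18 | (3S)-2-[(1S,2S,3S)-3-[(tert-butyldimethylsilyl)oxy]-4-methyl-2-[(triethylsilyl)oxy]cyclohex-4-en-1-yl]-6-methylhepta-1,5-dien-3-ol | C=C([C@H](CC=C(C)C)O)[C@@H]1CC=C(C)[C@H](O[Si](C)(C)C(C)(C)C)[C@H]1O[Si](CC)(CC)CC | intermediate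
19 | angelic acid, (2Z)-2-methylbut-2-enoic acid | C/C=C(/C)C(=O)O | starting material
20 | (3S)-2-[(1S,2S,3S)-3-[(tert-butyldimethylsilyl)oxy]-4-methyl-2-[(triethylsilyl)oxy]cyclohex-4-en-1-yl]-6-methylhepta-1,5-dien-3-yl (2Z)-2-methylbut-2-enoate | C=C([C@H](CC=C(C)C)OC(=O)/C(C)=C\C)[C@@H]1CC=C(C)[C@H](O[Si](C)(C)C(C)(C)C)[C@H]1O[Si](CC)(CC)CC | intermediate
21 | (3S)-2-[(1S,2S,3S)-3-[(tert-butyldimethylsilyl)oxy]-2-hydroxy-4-methylcyclohex-4-en-1-yl]-6-methylhepta-1,5-dien-3-yl (2Z)-2-methylbut-2-enoate | C=C([C@H](CC=C(C)C)OC(=O)/C(C)=C\C)[C@@H]1CC=C(C)[C@H](O[Si](C)(C)C(C)(C)C)[C@H]1O | intermediate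
22 | (1S,2S,6S)-2-[(tert-butyldimethylsilyl)oxy]-3-methyl-6-[(3S)-6-methyl-3-{[(2Z)-2-methylbut-2-enoyl]oxy}hepta-1,5-dien-2-yl]cyclohex-3-en-1-yl (2Z)-2-methylbut-2-enoate | C=C([C@H](CC=C(C)C)OC(=O)/C(C)=C\C)[C@@H]1CC=C(C)[C@H](O[Si](C)(C)C(C)(C)C)[C@H]1OC(=O)/C(C)=C\C | intermediate
23 | (1S,2S,6S)-2-hydroxy-3-methyl-6-[(3S)-6-methyl-3-{[(2Z)-2-methylbut-2-enoyl]oxy}hepta-1,5-dien-2-yl]cyclohex-3-en-1-yl (2Z)-2-methylbut-2-enoate | C=C([C@H](CC=C(C)C)OC(=O)/C(C)=C\C)[C@@H]1CC=C(C)[C@H](O)[C@H]1OC(=O)/C(C)=C\C | intermediate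
24 | (1R,2R,3S,4S,6S)-2-hydroxy-1-methyl-4-[(3S)-6-methyl-3-{[(2Z)-2-methylbut-2-enoyl]oxy}hepta-1,5-dien-2-yl]-7-oxabicyclo[4.1.0]heptan-3-yl (2Z)-2-methylbut-2-enoate | C=C([C@H](CC=C(C)C)OC(=O)/C(C)=C\C)[C@@H]1C[C@@H]2O[C@]2(C)[C@H](O)[C@H]1OC(=O)/C(C)=C\C | intermediate
25 | (1R,2R,3S,4S,6S)-4-[(3S)-4-[(2R)-3,3-dimethyloxiran-2-yl]-3-{[(2Z)-2-methylbut-2-enoyl]oxy}but-1-en-2-yl]-2-hydroxy-1-methyl-7-oxabicyclo[4.1.0]heptan-3-yl (2Z)-2-methylbut-2-enoate | C=C([C@H](C[C@H]1OC1(C)C)OC(=O)/C(C)=C\C)[C@@H]1C[C@@H]2O[C@]2(C)[C@H](O)[C@H]1OC(=O)/C(C)=C\C | intermediate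
26 | (1S,3S,4S,6S)-4-[(3S)-4-[(2R)-3,3-dimethyloxiran-2-yl]-3-{[(2Z)-2-methylbut-2-enoyl]oxy}but-1-en-2-yl]-1-methyl-2-oxo-7-oxabicyclo[4.1.0]heptan-3-yl (2Z)-2-methylbut-2-enoate | C=C([C@H](C[C@H]1OC1(C)C)OC(=O)/C(C)=C\C)[C@@H]1C[C@@H]2O[C@]2(C)C(=O)[C@H]1OC(=O)/C(C)=C\C | target

**Step count and risks**

Total step count: 20. Longest linear sequence: 18 steps (4 to 26, steps 3 to 20); steps 1 and 2 form the side branch that enters at step 5.

Steps most likely to fail:

Step 5. In the second stage the alkenyllithium may be consumed by proton transfer (from the silazane or intramolecularly from C5–H) or may add to the ester carbonyl in the 5-exo mode, and re-enolisation may erode the C5 configuration. Fallback: the two bonds are made in separate flasks with a carbonyl-selective, non-basic metal. Setting out from 6 and 3, the alkylation alone (LiN(SiMe3)2, THF, −78 to −15 °C) gives isolated 7. O6 is silylated (Et3SiCl, imidazole) to give tert-butyl (2R,3S)-2-[(2Z)-3-iodobut-2-en-1-yl]-4-(morpholin-4-yl)-4-oxo-3-[(triethylsilyl)oxy]butanoate F1. The morpholine amide is reduced with Cp2Zr(H)Cl (THF, rt) to the aldehyde tert-butyl (2R,3S)-2-[(2Z)-3-iodobut-2-en-1-yl]-4-oxo-3-[(triethylsilyl)oxy]butanoate F2. Nozaki–Hiyama–Kishi cyclisation (CrCl2, NiCl2 cat., DMF, rt), which leaves esters alone, closes C1–C2 to tert-butyl (1R,2S)-3-hydroxy-4-methyl-2-[(triethylsilyl)oxy]cyclohex-4-ene-1-carboxylate F3 (both C3 epimers). Dess–Martin oxidation converges both epimers on 10, where the route is rejoined.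

Step 11. Premature hydride transfer to the alkenylpalladium (plain reduction of the triflate), slow oxidative addition at the hindered enol triflate, or isomerisation of the sensitive 2-substituted acrolein may occur. Fallback: the side chain is joined convergently without the enal. Setting out from 15, Nozaki–Hiyama–Kishi coupling (CrCl2, NiCl2 cat., DMF, rt) with 4-methylpent-3-enal F4 (Dess–Martin oxidation of commercial 4-methylpent-3-en-1-ol, used at once) gives 2-[(1S,2S,3S)-3-[(tert-butyldimethylsilyl)oxy]-4-methyl-2-[(triethylsilyl)oxy]cyclohex-4-en-1-yl]-6-methylhepta-1,5-dien-3-ol F5 as a mixture of C8 epimers. Dess–Martin oxidation gives 2-[(1S,2S,3S)-3-[(tert-butyldimethylsilyl)oxy]-4-methyl-2-[(triethylsilyl)oxy]cyclohex-4-en-1-yl]-6-methylhepta-1,5-dien-3-one F6. Corey–Bakshi–Shibata reduction with the (R)-methyl oxazaborolidine and BH3·SMe2 (alkenyl as the large group) gives the 8S alcohol 18, where the route is rejoined; steps 12 and 13 are bypassed.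

Step 16. Acylation of the hindered ring hydroxyl, flanked by the silyloxy carbon and the branched side chain, may stay incomplete under the catalyst-free conditions, and forcing conditions or nucleophilic catalysts may isomerise the Z acyl group to the E (tigloyl) isomer. Fallback: the Z alkene is built after the acylation. Setting out from 21, the ring hydroxyl is esterified with 2-(diphenoxyphosphoryl)propanoic acid (DCC, DMAP cat., CH2Cl2, 0 °C to rt), an acyl donor that carries no isomerisable alkene, to give (3S)-2-[(1S,2S,3S)-3-[(tert-butyldimethylsilyl)oxy]-2-{[2-(diphenoxyphosphoryl)propanoyl]oxy}-4-methylcyclohex-4-en-1-yl]-6-methylhepta-1,5-dien-3-yl (2Z)-2-methylbut-2-enoate F7. A Z-selective Horner–Wadsworth–Emmons reaction of the diaryl phosphonate with acetaldehyde (NaH, THF, −78 °C) then builds the angeloyl alkene in place and gives 22, where the route is rejoined.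

**Further compounds**

F1 | step 5 | tert-butyl (2R,3S)-2-[(2Z)-3-iodobut-2-en-1-yl]-4-(morpholin-4-yl)-4-oxo-3-[(triethylsilyl)oxy]butanoate | CC(C)(C)OC(=O)[C@@H]([C@H](O[Si](CC)(CC)CC)C(=O)N1CCOCC1)C/C=C(/C)I
F2 | step 5 | tert-butyl (2R,3S)-2-[(2Z)-3-iodobut-2-en-1-yl]-4-oxo-3-[(triethylsilyl)oxy]butanoate | CC(C)(C)OC(=O)[C@@H]([C@H](O[Si](CC)(CC)CC)C=O)C/C=C(/C)I
F3 | step 5 | tert-butyl (1R,2S)-3-hydroxy-4-methyl-2-[(triethylsilyl)oxy]cyclohex-4-ene-1-carboxylate (both C3 epimers) | CC(C)(C)OC(=O)[C@@H]1CC=C(C)C(O)[C@H]1O[Si](CC)(CC)CC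
F4 | step 11 | 4-methylpent-3-enal | CC(C)=CCC=O
F5 | step 11 | 2-[(1S,2S,3S)-3-[(tert-butyldimethylsilyl)oxy]-4-methyl-2-[(triethylsilyl)oxy]cyclohex-4-en-1-yl]-6-methylhepta-1,5-dien-3-ol (both C3 epimers of the chain) | C=C(C(O)CC=C(C)C)[C@@H]1CC=C(C)[C@H](O[Si](C)(C)C(C)(C)C)[C@H]1O[Si](CC)(CC)CC
F6 | step 11 | 2-[(1S,2S,3S)-3-[(tert-butyldimethylsilyl)oxy]-4-methyl-2-[(triethylsilyl)oxy]cyclohex-4-en-1-yl]-6-methylhepta-1,5-dien-3-one | C=C(C(=O)CC=C(C)C)[C@@H]1CC=C(C)[C@H](O[Si](C)(C)C(C)(C)C)[C@H]1O[Si](CC)(CC)CC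
F7 | step 16 | (3S)-2-[(1S,2S,3S)-3-[(tert-butyldimethylsilyl)oxy]-2-{[2-(diphenoxyphosphoryl)propanoyl]oxy}-4-methylcyclohex-4-en-1-yl]-6-methylhepta-1,5-dien-3-yl (2Z)-2-methylbut-2-enoate (phosphonate α-carbon not defined) | C=C([C@H](CC=C(C)C)OC(=O)/C(C)=C\C)[C@@H]1CC=C(C)[C@H](O[Si](C)(C)C(C)(C)C)[C@H]1OC(=O)C(C)P(=O)(Oc1ccccc1)Oc1ccccc1
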